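# Proposed synthesis of CNP0407898.5 by acylketene amidation and Lacey–Dieckmann closure

## Structural features

The target is a 1,4-dihydroxypyridin-2(1H)-one whose C3 carries a ketone carbonyl bonded to C1 of a trans-fused 2,6-dimethyl-octahydronaphthalene (ring A saturated, ring B holding the C3=C4 alkene) and whose C5 is bonded to the tertiary carbinol carbon C1′ of a 7-oxabicyclo[4.1.0]heptane, a cyclohexane with a C5′–C6′ epoxide and a secondary alcohol at C4′. The decalin has five stereocentres, of which C2, C1, C8a and C4a are contiguous and C6 is remote; the C1 acyl group is cis to the C2 methyl and trans to the C8a–C8 bond, and the C6 methyl is equatorial. The oxygenated ring has four contiguous stereocentres (C1′, C6′, C5′, C4′), with the epoxide oxygen cis to the C1′ hydroxyl and trans to the C4′ hydroxyl. The fragile groups are the epoxide next to a tertiary carbinol that is benzylic to an electron-rich hydroxypyridone (ionisation under acid, or attack of the pyridone C4 hydroxyl on C6′), the reducible N–O bond, the epimerisable C1 centre α to the ketone, the ring B alkene toward electrophilic oxidants, and the acidic, chelating 3-acyl-4-hydroxypyridone. The real difficulty is to join two stereochemically dense halves through a fully substituted heteroaromatic ring, and to place oxygen on nitrogen, without exposing these groups to acid, reductants or strong electrophiles. The key step uses the fact that N1–C2(=O)–C3(acyl)–C4(OH) of the pyridone is a cyclised β-keto amide. N1–C2 is an amide bond that an acylketene carrying the decalin can form, and C3–C4 is a Claisen bond to an ester carbon that the oxygenated fragment can carry together with N1, C6 and C5.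

## Logic of the disconnections

**24 ⇒ 23.** The two hydroxyls at C1′ and C4′ are traced back to O–Si bonds. A free C1′ hydroxyl would open retro-aldol and acylation pathways in every earlier basic or electrophilic step, so the diol is carried as ethers. No skeletal simplification results. The forward step must cleave both ethers with a fluoride source buffered well enough to spare the epoxide and the N–O bond.

**23 ⇒ 21.** The N1–O bond is cut. A nitrogen that already carries oxygen would sit as an oxime and not as the primary enamine that the ring-forming step needs, and the N–O bond is the weakest bond toward reduction, so it is made late. The gain is an N–H pyridone that the ring-forming step delivers directly. The forward step must transfer oxygen to nitrogen only, in the presence of the ring B alkene, the epoxide and two silyl ethers.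

**21 ⇒ 10 + 18.** N1–C2 and C3–C4 are cut. This opens the only ring that joins the halves and divides the nine stereocentres five to four between fragments of similar size. No stereocentre is formed at the union. The forward step must N-acylate a weakly nucleophilic vinylogous carbamate and then close the ring with base, without β-elimination of the C1′ silyl ether and without epimerisation at C1.

**18 ⇒ 17.** The C6–N bond of the enamine is cut back to an α-formyl ester. Nitrogen then comes from the simplest possible source. The forward condensation must be mild enough for two silyl ethers and the epoxide.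

**17 ⇒ 14.** The aldehyde is traced to a dimethyl acetal and the C1′ silyl ether to the free tertiary alcohol. The acetal carries the latent C6 carbon through the basic carbon–carbon bond formation. The forward step must unmask it without protic acid and cap the tertiary alcohol before any base is applied again.

**14 ⇒ 12 + 13.** The bond between C1′ and the ester α-carbon (the future pyridone C5) is cut, an aldol retron. One reagent supplies C4, C5 and C6 of the pyridone, and C1′ is set in this step. The forward addition must take place on the carbonyl face opposite the epoxide and must outrun enolisation and retro-aldol cleavage.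

**12 ⇒ 11.** The two epoxide C–O bonds are cut, leaving an enone with a single stereocentre. The forward epoxidation must be anti to the silyloxy group at the adjacent carbon.

**10 ⇒ 7 + 8, and 7 ⇒ 6.** The bond between the acyl carbon and C5 of the dioxanedione is cut. The path runs through 9 back to 7 and then to 6, so the acylketene precursor comes from a plain carboxyl group. The forward acylation and the saponification must leave C1 unepimerised.

**6 ⇒ 5.** C1–C2 and C4a–C8a are cut, the retron of an intramolecular [4+2] cycloaddition. Both rings and four stereocentres collapse to an acyclic triene with one stereocentre. The forward step needs an E,E-diene, an E-dienophile, endo selectivity and facial control by the C6 methyl.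

**5 ⇒ 3 + 4.** The C8=C9 double bond of the chain is cut, an olefination. The diene arrives as a four-carbon reagent. The forward step must give the E alkene and must choose the aldehyde over the enoate.

**3 ⇒ 1 + 2.** The C2=C3 double bond of the enoate is cut, a cross-metathesis. Both partners are purchasable and the stereocentre comes from the chiral pool. The forward step must engage a trisubstituted alkene in the presence of a free aldehyde.

## Other disconnections considered

**Alternative 1:** The cut runs through C4a–C5 and C8–C8a, so ring A is made by an intermolecular Diels–Alder reaction.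
- Forward key step: the cis-fused bicyclic enone A1 would come from the unsubstituted alkene of quinone monoketal A2 and isoprene A3. Endo approach and face selection would be imposed by the chiral Lewis acid prepared from the titanium salt TiCl2(OiPr)2 A4 and the diol 1,1′-bi-2-naphthol A5.
- In its favour: stereochemistry is controlled by the catalyst made from A4 and A5, the feedstock is achiral, and either enantiomer is open. A1 already holds every ring carbon of the decalin, with oxygen at C1 and C4 and methyl groups on C2 and C6.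
- Against it here: A1 is cis-fused, so C8a must be epimerised through the C1 ketone. The C6 methyl sits on an alkene, so its configuration must come from a later face-selective hydrogenation that spares the enone. C1 must be homologated by one carbon with control of C1 and C2. The C4 ketal oxygen must be removed while the C3=C4 alkene is installed.
- Comparison: on absolute stereocontrol the alternative is the better of the two, since it needs neither a purchased stereocentre nor substrate-controlled facial selectivity. On mechanism both are [4+2] cycloadditions and are equal. On structure and step economy the chosen plan is better: its intramolecular cycloaddition gives both rings, the trans fusion, four stereocentres and the right oxidation level at C1 in one step. The pyridone assembly is unaffected, so on that point the plans are equal.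

**Alternative 2:** The cut is at C1′–O and C6′–O of an epoxide placed on a pyridone that is already complete.
- Forward key step: vinyl epoxide A6 would arise by Shi epoxidation of the aryl-bearing trisubstituted alkene of dienyl pyridone A7. A later step under zerovalent palladium catalysis would shift the allylic oxygen into a 1,4 relationship (ionisation at C6′, oxygen nucleophile at C4′). A hydroxyl-directed epoxidation of C5′=C6′ would complete the ring.
- In its favour: C1′ is set under reagent control. The N–O bond is present from the start as an N-alkoxy pyridone, so no late N-hydroxylation is needed; on this point the alternative is better than the chosen plan. A7 is flat and should be reachable by cross-coupling.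
- Against it here: A6 has no acyl group at C3, so the decalin must be attached later by C-acylation of a hindered pyridone beside an epoxy alcohol. The target has the C1′ and C4′ oxygens trans. Outer-sphere attack on an allyl–palladium intermediate would be expected to return the new oxygen on the face the epoxide oxygen left, so an inner-sphere delivery or a later inversion would have to be planned. The electron-rich dialkoxypyridone and the second alkene of the diene could compete for the dioxirane. The tertiary, aryl-stabilised C–O bond of A6 is likely to be labile.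
- Comparison: the number of stereocontrolling events on this ring is equal (three in each plan). The chosen plan performs them on a six-carbon fragment by substrate control before coupling, and merges ring formation with fragment union. The alternative is more linear after its key step and should need more steps to reach the acylated target.

**Alternative 3:** The cut is C4a–C8a, so ring A alone is closed.
- Forward key step: the all-equatorial cyclohexane A8 would come from alkylidene malonate A9, the Knoevenagel product of 1 with dimethyl malonate A11, by an intramolecular ene reaction promoted by a mild Lewis acid such as zinc dibromide A10.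
- In its favour: it starts from the same chiral-pool compound 1, so the plans are equal on chiral economy. It is short, and A10 and A11 are cheap. The chair-like ene transition state sets both future ring-fusion carbons trans with the C6 methyl equatorial. For those two centres it is at least the equal of the chosen cycloaddition, and it is better in that it depends neither on diene geometry nor on an endo preference.
- Against it here: A8 contains only ring A. Ring B, with C1, C2, the C3=C4 alkene and the carboxyl carbon, must still be built from the isopropenyl and malonate groups. One ester carbon must be removed or reduced, the isopropenyl group functionalised, the ring closed, and two more stereocentres set under substrate control.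
- Comparison: both key steps are Lewis acid-promoted pericyclic closures and are equal in mechanistic reliability. The chosen plan is better on structure and step economy, since it forms both rings and four stereocentres at once.

Key step: step 10

Assumption: 4 and 11 are treated as catalogue compounds, and 18 is drawn as its hydrogen-bonded Z isomer although the E and Z forms of such push–pull enamines are expected to interconvert.

## Route

Step 1
Reactants: 1 (R)-citronellal; 2 methyl acrylate
Product: 3 methyl (2E,6R)-6-methyl-8-oxooct-2-enoate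
Conditions: 2 (5 equiv), RuCl2(H2IMes)(=CH-C6H4-2-OiPr) (second-generation Hoveyda–Grubbs catalyst, 3 mol%), CH2Cl2, 40 °C
Reagents that add atoms: methyl acrylate (2), `C=CC(=O)OC`
Why: Olefin cross-metathesis: the isopropylidene terminus of 1 exchanges with the acrylate and expels volatile 2-methylpropene, and the electron-poor partner should give the E-enoate. The aldehyde and the stereocentre are not touched by the ruthenium carbene.

Step 2
Reactants: 3 methyl (2E,6R)-6-methyl-8-oxooct-2-enoate; 4 diethyl [(2E)-but-2-en-1-yl]phosphonate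
Product: 5 methyl (2E,6R,8E,10E)-6-methyldodeca-2,8,10-trienoate
Conditions: 4, n-BuLi, THF/DMPU, −78 °C; then 3, −78 °C → rt
Reagents that add atoms: diethyl [(2E)-but-2-en-1-yl]phosphonate (4), `C/C=C/CP(=O)(OCC)OCC`
Why: Horner–Wadsworth–Emmons olefination with an allylic phosphonate anion, which should attack the aldehyde through its α-carbon far faster than it adds to the β-alkyl enoate at −78 °C and then eliminate to the E alkene. The E geometry of the crotyl unit is carried over and no stereocentre is formed.

Step 3
Reactants: 5 methyl (2E,6R,8E,10E)-6-methyldodeca-2,8,10-trienoate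
Product: 6 methyl (1R,2R,4aS,6R,8aR)-2,6-dimethyl-1,2,4a,5,6,7,8,8a-octahydronaphthalene-1-carboxylate
Conditions: EtAlCl2 (1.0 equiv), CH2Cl2, −20 °C → rt; aq. HCl work-up
Reagents that add atoms: none
Why: Lewis acid-promoted intramolecular Diels–Alder reaction through the endo transition state (ester carbonyl under the diene), which for an E,E-diene and an E-dienophile gives the trans-fused system with the C1 ester cis to the C2 methyl. The chair-like tether places the C6 methyl equatorial, and this resident centre fixes the absolute sense of C1, C2, C4a and C8a. Any 8Z isomer of 5 cannot easily reach the s-cis diene conformation and should be left behind.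

Step 4
Reactants: 6 methyl (1R,2R,4aS,6R,8aR)-2,6-dimethyl-1,2,4a,5,6,7,8,8a-octahydronaphthalene-1-carboxylate
Product: 7 (1R,2R,4aS,6R,8aR)-2,6-dimethyl-1,2,4a,5,6,7,8,8a-octahydronaphthalene-1-carboxylic acid
Conditions: LiOH·H2O, THF/MeOH/H2O, 60 °C; then 1 M HCl
Reagents that add atoms: lithium hydroxide, `[Li+].[OH-]`
Why: Saponification of a hindered equatorial ester. C1 is already in its more stable equatorial arrangement, so base should not erode it.

Step 5
Reactants: 7 (1R,2R,4aS,6R,8aR)-2,6-dimethyl-1,2,4a,5,6,7,8,8a-octahydronaphthalene-1-carboxylic acid; 8 2,2-dimethyl-1,3-dioxane-4,6-dione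
Product: 10 5-{hydroxy[(1R,2R,4aS,6R,8aR)-2,6-dimethyl-1,2,4a,5,6,7,8,8a-octahydronaphthalen-1-yl]methylidene}-2,2-dimethyl-1,3-dioxane-4,6-dione, via decalin acid chloride 9 (not isolated)
Conditions: (COCl)2, DMF (cat.), CH2Cl2, 0 °C → rt; evaporate; then 8, pyridine, DMAP (cat.), CH2Cl2, 0 °C → rt
Reagents that add atoms: 2,2-dimethyl-1,3-dioxane-4,6-dione (8), `CC1(C)OC(=O)CC(=O)O1`; oxalyl chloride, `O=C(Cl)C(=O)Cl` (chlorine held only in 9)
Why: C-Acylation of the dioxanedione by an acid chloride gives the enolised acyl derivative. A weak base at low temperature avoids ketene formation from 9 and so should preserve C1.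

Step 6
Reactants: 11 (4S)-4-{[tert-butyl(dimethyl)silyl]oxy}cyclohex-2-en-1-one
Product: 12 (1R,5S,6S)-5-{[tert-butyl(dimethyl)silyl]oxy}-7-oxabicyclo[4.1.0]heptan-2-one
Conditions: 30% aq. H2O2, benzyltrimethylammonium hydroxide (cat.), THF, 0 °C
Reagents that add atoms: hydrogen peroxide, `OO`
Why: Weitz–Scheffer nucleophilic epoxidation. Hydroperoxide should add to the β-carbon anti to the adjacent silyloxy group and the enolate then closes the epoxide on the same face, which sets both epoxide carbons trans to the C–O bond already present.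

Step 7
Reactants: 12 (1R,5S,6S)-5-{[tert-butyl(dimethyl)silyl]oxy}-7-oxabicyclo[4.1.0]heptan-2-one; 13 methyl 3,3-dimethoxypropanoate
Product: 14 methyl 2-[(1R,2R,5S,6S)-5-{[tert-butyl(dimethyl)silyl]oxy}-2-hydroxy-7-oxabicyclo[4.1.0]heptan-2-yl]-3,3-dimethoxypropanoate
Conditions: 13, LiN(iPr)2 (LDA), THF, −78 °C; then 12, −78 °C; AcOH quench at −78 °C
Reagents that add atoms: methyl 3,3-dimethoxypropanoate (13), `COC(=O)CC(OC)OC`
Why: Aldol addition of a lithium ester enolate to a ketone. Attack should occur on the carbonyl face opposite the epoxide oxygen (dipole and torsional control), so the new C–C bond is trans and the tertiary hydroxyl cis to the epoxide, which sets C1′. The centre α to the ester forms as a mixture that becomes sp2 in step 9, and the cold acidic quench guards against retro-aldol cleavage.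

Step 8
Reactants: 14 methyl 2-[(1R,2R,5S,6S)-5-{[tert-butyl(dimethyl)silyl]oxy}-2-hydroxy-7-oxabicyclo[4.1.0]heptan-2-yl]-3,3-dimethoxypropanoate
Product: 17 methyl 2-[(1R,2R,5S,6S)-5-{[tert-butyl(dimethyl)silyl]oxy}-2-[(triethylsilyl)oxy]-7-oxabicyclo[4.1.0]heptan-2-yl]-3-oxopropanoate, via triethylsilyl ether acetal 15 (not isolated), via collidinium triflate 16 (not isolated)
Conditions: TESOTf (3.5 equiv), 2,4,6-collidine (5 equiv), CH2Cl2, −78 → 0 °C; then H2O, 0 °C → rt
Reagents that add atoms: triethylsilyl trifluoromethanesulfonate, `CC[Si](CC)(CC)OS(=O)(=O)C(F)(F)F`; water, `O`; 2,4,6-trimethylpyridine, `Cc1cc(C)nc(C)c1` (held only in 16)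
Why: The silyl triflate silylates the tertiary alcohol and, with collidine, turns the dimethyl acetal into a collidinium N,O-acetal salt that water hydrolyses to the aldehyde. This is a known non-protic cleavage of aldehyde acetals that leaves silyl ethers and epoxides intact. The side chain is trans to the epoxide oxygen, so the epoxide cannot reach the activated acetal carbon.

Step 9
Reactants: 17 methyl 2-[(1R,2R,5S,6S)-5-{[tert-butyl(dimethyl)silyl]oxy}-2-[(triethylsilyl)oxy]-7-oxabicyclo[4.1.0]heptan-2-yl]-3-oxopropanoate
Product: 18 methyl (2Z)-3-amino-2-[(1R,2R,5S,6S)-5-{[tert-butyl(dimethyl)silyl]oxy}-2-[(triethylsilyl)oxy]-7-oxabicyclo[4.1.0]heptan-2-yl]prop-2-enoate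
Conditions: NH4OAc (5 equiv), MeOH, rt
Reagents that add atoms: ammonium acetate, `CC(=O)[O-].[NH4+]`
Why: Condensation of an α-formyl ester with ammonia gives the vinylogous carbamate. Conjugation and the N–H···O=C hydrogen bond should favour the Z enamine, and the buffered medium spares both silyl ethers and the epoxide.

Step 10
Reactants: 10 5-{hydroxy[(1R,2R,4aS,6R,8aR)-2,6-dimethyl-1,2,4a,5,6,7,8,8a-octahydronaphthalen-1-yl]methylidene}-2,2-dimethyl-1,3-dioxane-4,6-dione; 18 methyl (2Z)-3-amino-2-[(1R,2R,5S,6S)-5-{[tert-butyl(dimethyl)silyl]oxy}-2-[(triethylsilyl)oxy]-7-oxabicyclo[4.1.0]heptan-2-yl]prop-2-enoate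
Product: 21 3-{[(1R,2R,4aS,6R,8aR)-2,6-dimethyl-1,2,4a,5,6,7,8,8a-octahydronaphthalen-1-yl]carbonyl}-5-[(1R,2R,5S,6S)-5-{[tert-butyl(dimethyl)silyl]oxy}-2-[(triethylsilyl)oxy]-7-oxabicyclo[4.1.0]heptan-2-yl]-4-hydroxypyridin-2(1H)-one, via acylketene 19 (not isolated), via β-keto enamide 20 (not isolated)
Conditions: 10 (1.3 equiv, slow addition) to 18, toluene, 90 °C; cool to 0 °C; KOtBu (3 equiv), THF, 0 °C → rt; AcOH quench
Reagents that add atoms: none
Why: On heating, 10 fragments by a retro-[4+2] process with loss of acetone and CO2 to acylketene 19, which slow addition keeps dilute. The NH2 group of 18 adds to the ketene carbon to give β-keto enamide 20 and the N1–C2 bond; the enamine carbon terminus is fully substituted and next to a quaternary centre, so C-acylation or cycloaddition at C=C cannot lead to a stable product. KOtBu then deprotonates the C3 methylene of 20, and the stabilised carbanion attacks the methyl ester in a 6-exo-trig acyl substitution that forms C3–C4 and the only new ring. Loss of methoxide and tautomerisation to the aromatic 4-hydroxy-2-pyridone salt make the closure irreversible. No stereocentre is created, and enamide geometry does not matter because push–pull enamides isomerise under base and funnel to the cyclisable Z form. The step needs N- over C-acylation and closure without β-elimination of the C1′ silyl ether or epimerisation at C1: the ester α-carbon is sp2 and cannot form an enolate, and base removes the far more acidic C3 proton, which keeps C1 protonated. The closest known reaction type is aminolysis of acyl dioxanediones through acylketenes followed by Lacey–Dieckmann cyclisation to 3-acyl tetramic acids and 3-acyl-4-hydroxy-2-pyridones.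

Step 11
Reactants: 21 3-{[(1R,2R,4aS,6R,8aR)-2,6-dimethyl-1,2,4a,5,6,7,8,8a-octahydronaphthalen-1-yl]carbonyl}-5-[(1R,2R,5S,6S)-5-{[tert-butyl(dimethyl)silyl]oxy}-2-[(triethylsilyl)oxy]-7-oxabicyclo[4.1.0]heptan-2-yl]-4-hydroxypyridin-2(1H)-one
Product: 23 3-{[(1R,2R,4aS,6R,8aR)-2,6-dimethyl-1,2,4a,5,6,7,8,8a-octahydronaphthalen-1-yl]carbonyl}-5-[(1R,2R,5S,6S)-5-{[tert-butyl(dimethyl)silyl]oxy}-2-[(triethylsilyl)oxy]-7-oxabicyclo[4.1.0]heptan-2-yl]-1,4-dihydroxypyridin-2(1H)-one, via bis(trimethylsilyloxy)pyridine 22 (not isolated)
Conditions: HN(SiMe3)2, Me3SiCl (cat.), toluene, 90 °C; evaporate; MoO5·pyridine·HMPA (1.5 equiv), CH2Cl2, rt; aq. Na2H2EDTA work-up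
Reagents that add atoms: MoO5·pyridine·HMPA (oxygen), `O=[Mo]12(OO1)OO2.c1ccncc1.CN(C)P(=O)(N(C)C)N(C)C`; hexamethyldisilazane, `C[Si](C)(C)N[Si](C)(C)C` (silicon held only in 22)
Why: Bis-O-silylation turns the pyridone into a 2,4-bis(silyloxy)pyridine with a nucleophilic ring nitrogen. Oxygen transfer from the peroxo complex of hexavalent molybdenum gives the N-oxide, which collapses to the 1-hydroxy-2-pyridone on work-up; this is a known N-hydroxylation of 2-pyridones, 3-acyl-4-hydroxy members included. The reagent is a poor epoxidant of unactivated 1,2-disubstituted alkenes at room temperature, which should protect ring B.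

Step 12
Reactants: 23 3-{[(1R,2R,4aS,6R,8aR)-2,6-dimethyl-1,2,4a,5,6,7,8,8a-octahydronaphthalen-1-yl]carbonyl}-5-[(1R,2R,5S,6S)-5-{[tert-butyl(dimethyl)silyl]oxy}-2-[(triethylsilyl)oxy]-7-oxabicyclo[4.1.0]heptan-2-yl]-1,4-dihydroxypyridin-2(1H)-one
Product: 24 3-{[(1R,2R,4aS,6R,8aR)-2,6-dimethyl-1,2,4a,5,6,7,8,8a-octahydronaphthalen-1-yl]carbonyl}-5-[(1R,2R,5S,6R)-2,5-dihydroxy-7-oxabicyclo[4.1.0]heptan-2-yl]-1,4-dihydroxypyridin-2(1H)-one (CNP0407898.5)
Conditions: HF·pyridine, pyridine, THF, 0 °C → rt
Reagents that add atoms: none
Why: Fluoride-mediated cleavage of the tertiary triethylsilyl and secondary tert-butyldimethylsilyl ethers. Pyridine buffering is chosen to avoid both acid-promoted opening of the epoxide and base-promoted attack of the pyridone C4 hydroxyl on it.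

## Compound list

```
1 | (R)-citronellal, (3R)-3,7-dimethyloct-6-enal | C[C@H](CCC=C(C)C)CC=O | starting material
2 | methyl acrylate | C=CC(=O)OC | starting material
3 | methyl (2E,6R)-6-methyl-8-oxooct-2-enoate | C[C@H](CC/C=C/C(=O)OC)CC=O | intermediate
4 | diethyl [(2E)-but-2-en-1-yl]phosphonate | C/C=C/CP(=O)(OCC)OCC | starting material
5 | methyl (2E,6R,8E,10E)-6-methyldodeca-2,8,10-trienoate | C[C@H](CC/C=C/C(=O)OC)C/C=C/C=C/C | intermediate
6 | methyl (1R,2R,4aS,6R,8aR)-2,6-dimethyl-1,2,4a,5,6,7,8,8a-octahydronaphthalene-1-carboxylate (trans-fused; ester cis to the C2 methyl; C6 methyl equatorial) | C[C@@H]1CC[C@H]2[C@H](C(=O)OC)[C@H](C)C=C[C@@H]2C1 | intermediate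
7 | (1R,2R,4aS,6R,8aR)-2,6-dimethyl-1,2,4a,5,6,7,8,8a-octahydronaphthalene-1-carboxylic acid | C[C@@H]1CC[C@H]2[C@H](C(=O)O)[C@H](C)C=C[C@@H]2C1 | intermediate
8 | 2,2-dimethyl-1,3-dioxane-4,6-dione | CC1(C)OC(=O)CC(=O)O1 | starting material
9 | (1R,2R,4aS,6R,8aR)-2,6-dimethyl-1,2,4a,5,6,7,8,8a-octahydronaphthalene-1-carbonyl chloride | C[C@@H]1CC[C@H]2[C@H](C(=O)Cl)[C@H](C)C=C[C@@H]2C1 | intermediate (not isolated)
10 | 5-{hydroxy[(1R,2R,4aS,6R,8aR)-2,6-dimethyl-1,2,4a,5,6,7,8,8a-octahydronaphthalen-1-yl]methylidene}-2,2-dimethyl-1,3-dioxane-4,6-dione | C[C@@H]1CC[C@H]2[C@H](C(O)=C3C(=O)OC(C)(C)OC3=O)[C@H](C)C=C[C@@H]2C1 | intermediate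
11 | (4S)-4-{[tert-butyl(dimethyl)silyl]oxy}cyclohex-2-en-1-one | O=C1CC[C@H](O[Si](C)(C)C(C)(C)C)C=C1 | starting material
12 | (1R,5S,6S)-5-{[tert-butyl(dimethyl)silyl]oxy}-7-oxabicyclo[4.1.0]heptan-2-one (epoxide trans to the silyloxy group) | O=C1CC[C@H](O[Si](C)(C)C(C)(C)C)[C@H]2O[C@H]21 | intermediate
13 | methyl 3,3-dimethoxypropanoate | COC(=O)CC(OC)OC | starting material
14 | methyl 2-[(1R,2R,5S,6S)-5-{[tert-butyl(dimethyl)silyl]oxy}-2-hydroxy-7-oxabicyclo[4.1.0]heptan-2-yl]-3,3-dimethoxypropanoate (tertiary hydroxyl cis to the epoxide; both epimers at C2 of the propanoate) | COC(=O)C(C(OC)OC)[C@]1(O)CC[C@H](O[Si](C)(C)C(C)(C)C)[C@H]2O[C@H]21 | intermediate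
15 | methyl 2-[(1R,2R,5S,6S)-5-{[tert-butyl(dimethyl)silyl]oxy}-2-[(triethylsilyl)oxy]-7-oxabicyclo[4.1.0]heptan-2-yl]-3,3-dimethoxypropanoate (both epimers at C2 of the propanoate) | COC(=O)C(C(OC)OC)[C@]1(O[Si](CC)(CC)CC)CC[C@H](O[Si](C)(C)C(C)(C)C)[C@H]2O[C@H]21 | intermediate (not isolated)
16 | 1-{1,3-dimethoxy-3-oxo-2-[(1R,2R,5S,6S)-5-{[tert-butyl(dimethyl)silyl]oxy}-2-[(triethylsilyl)oxy]-7-oxabicyclo[4.1.0]heptan-2-yl]propyl}-2,4,6-trimethylpyridin-1-ium trifluoromethanesulfonate (mixture of side-chain epimers) | COC(=O)C(C(OC)[n+]1c(C)cc(C)cc1C)[C@]1(O[Si](CC)(CC)CC)CC[C@H](O[Si](C)(C)C(C)(C)C)[C@H]2O[C@H]21.[O-]S(=O)(=O)C(F)(F)F | intermediate (not isolated)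
17 | methyl 2-[(1R,2R,5S,6S)-5-{[tert-butyl(dimethyl)silyl]oxy}-2-[(triethylsilyl)oxy]-7-oxabicyclo[4.1.0]heptan-2-yl]-3-oxopropanoate (aldehyde and enol tautomers; both epimers at C2) | COC(=O)C(C=O)[C@]1(O[Si](CC)(CC)CC)CC[C@H](O[Si](C)(C)C(C)(C)C)[C@H]2O[C@H]21 | intermediate
18 | methyl (2Z)-3-amino-2-[(1R,2R,5S,6S)-5-{[tert-butyl(dimethyl)silyl]oxy}-2-[(triethylsilyl)oxy]-7-oxabicyclo[4.1.0]heptan-2-yl]prop-2-enoate | N/C=C(\C(=O)OC)[C@]1(O[Si](CC)(CC)CC)CC[C@H](O[Si](C)(C)C(C)(C)C)[C@H]2O[C@H]21 | intermediate
19 | 3-[(1R,2R,4aS,6R,8aR)-2,6-dimethyl-1,2,4a,5,6,7,8,8a-octahydronaphthalen-1-yl]-3-oxoprop-1-en-1-one (acylketene) | C[C@@H]1CC[C@H]2[C@H](C(=O)C=C=O)[C@H](C)C=C[C@@H]2C1 | intermediate (not isolated)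
20 | methyl (2Z)-3-({3-[(1R,2R,4aS,6R,8aR)-2,6-dimethyl-1,2,4a,5,6,7,8,8a-octahydronaphthalen-1-yl]-3-oxopropanoyl}amino)-2-[(1R,2R,5S,6S)-5-{[tert-butyl(dimethyl)silyl]oxy}-2-[(triethylsilyl)oxy]-7-oxabicyclo[4.1.0]heptan-2-yl]prop-2-enoate | C[C@@H]1CC[C@H]2[C@H](C(=O)CC(=O)N/C=C(\C(=O)OC)[C@]3(O[Si](CC)(CC)CC)CC[C@H](O[Si](C)(C)C(C)(C)C)[C@H]4O[C@H]43)[C@H](C)C=C[C@@H]2C1 | intermediate (not isolated)
21 | 3-{[(1R,2R,4aS,6R,8aR)-2,6-dimethyl-1,2,4a,5,6,7,8,8a-octahydronaphthalen-1-yl]carbonyl}-5-[(1R,2R,5S,6S)-5-{[tert-butyl(dimethyl)silyl]oxy}-2-[(triethylsilyl)oxy]-7-oxabicyclo[4.1.0]heptan-2-yl]-4-hydroxypyridin-2(1H)-one | C[C@@H]1CC[C@H]2[C@H](C(=O)c3c(O)c([C@]4(O[Si](CC)(CC)CC)CC[C@H](O[Si](C)(C)C(C)(C)C)[C@H]5O[C@H]54)c[nH]c3=O)[C@H](C)C=C[C@@H]2C1 | intermediate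
22 | [(1R,2R,4aS,6R,8aR)-2,6-dimethyl-1,2,4a,5,6,7,8,8a-octahydronaphthalen-1-yl]{5-[(1R,2R,5S,6S)-5-{[tert-butyl(dimethyl)silyl]oxy}-2-[(triethylsilyl)oxy]-7-oxabicyclo[4.1.0]heptan-2-yl]-2,4-bis[(trimethylsilyl)oxy]pyridin-3-yl}methanone | C[C@@H]1CC[C@H]2[C@H](C(=O)c3c(O[Si](C)(C)C)c([C@]4(O[Si](CC)(CC)CC)CC[C@H](O[Si](C)(C)C(C)(C)C)[C@H]5O[C@H]54)cnc3O[Si](C)(C)C)[C@H](C)C=C[C@@H]2C1 | intermediate (not isolated)
23 | 3-{[(1R,2R,4aS,6R,8aR)-2,6-dimethyl-1,2,4a,5,6,7,8,8a-octahydronaphthalen-1-yl]carbonyl}-5-[(1R,2R,5S,6S)-5-{[tert-butyl(dimethyl)silyl]oxy}-2-[(triethylsilyl)oxy]-7-oxabicyclo[4.1.0]heptan-2-yl]-1,4-dihydroxypyridin-2(1H)-one | C[C@@H]1CC[C@H]2[C@H](C(=O)c3c(O)c([C@]4(O[Si](CC)(CC)CC)CC[C@H](O[Si](C)(C)C(C)(C)C)[C@H]5O[C@H]54)cn(O)c3=O)[C@H](C)C=C[C@@H]2C1 | intermediate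
24 | 3-{[(1R,2R,4aS,6R,8aR)-2,6-dimethyl-1,2,4a,5,6,7,8,8a-octahydronaphthalen-1-yl]carbonyl}-5-[(1R,2R,5S,6R)-2,5-dihydroxy-7-oxabicyclo[4.1.0]heptan-2-yl]-1,4-dihydroxypyridin-2(1H)-one (epoxide cis to the tertiary hydroxyl and trans to the secondary hydroxyl) | C[C@@H]1CC[C@H]2[C@H](C(=O)c3c(O)c([C@]4(O)CC[C@H](O)[C@H]5O[C@H]54)cn(O)c3=O)[C@H](C)C=C[C@@H]2C1 | target
```

## Step count and least certain steps

Total: 12 steps. Longest linear sequence: 8 steps (steps 1–5, 10, 11 and 12 from 1); the branch from 11 is 7 steps (steps 6–12).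

**Step 10 (key step).** The most likely failure is consumption of the acylketene by dimerisation, or by traces of water followed by decarboxylation, before the weakly nucleophilic vinylogous carbamate nitrogen captures it. A second concern is acid-promoted loss of the tertiary silyl ether while the strongly acidic enol 10 is heated with 18. Fallback: set out from 10 and heat it with 2-methylpropane-2-thiol in toluene to obtain S-tert-butyl 3-[(1R,2R,4aS,6R,8aR)-2,6-dimethyl-1,2,4a,5,6,7,8,8a-octahydronaphthalen-1-yl]-3-oxopropanethioate F1. Treat F1 and 18 with AgOCOCF3 and Et3N in THF at room temperature, a thiophilic activation of a β-keto thioester that forms the amide without heat and without a free strong acid. Isolate 20, close it with KOtBu in THF, and rejoin the route at 21.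

**Step 11.** The most likely failure is over-oxidation by oxygen transfer to the ring B alkene, or stalling of the oxygen transfer at a hindered, chelating pyridine. Fallback: bring the N–O bond in with the nitrogen source. Set out from 17 and condense it with O-(tert-butyldimethylsilyl)hydroxylamine (pyridine, CH2Cl2, rt) to give the O-(tert-butyldimethylsilyl) oxime of 17 F2. Heat F2 with 10 in toluene at 90 °C. Acylation of oxime ethers that carry an α-hydrogen to N-alkoxy enamides is a known reaction class, and here 19 is the acyl donor; this should give the N-silyloxy β-keto enamide F3. If 19 instead adds across C=N to an oxazinone, the base of the next operation should open it by E1cB to the same F3. KOtBu in THF then closes F3 to the N-silyloxy pyridone F4. The HF·pyridine conditions of step 12 remove all three silyl groups, and the route is rejoined at 24.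

**Step 8.** The most likely failures are opening of the epoxide by the silyl triflate, and incomplete ionisation of an acetal that is deactivated by the neighbouring ester and shielded by the quaternary centre. Elimination to the methyl enol ether would be tolerable, since step 9 should convert it as well. Fallback: avoid the acetal. Set out from 12 and add the lithium dienolate of methyl but-3-enoate (LiN(iPr)2, THF, −78 °C, α-attack) to give methyl 2-[(1R,2R,5S,6S)-5-{[tert-butyl(dimethyl)silyl]oxy}-2-hydroxy-7-oxabicyclo[4.1.0]heptan-2-yl]but-3-enoate F5. Silylate with TESOTf and 2,6-lutidine at −78 °C to its triethylsilyl ether F6. Ozonolysis (O3, CH2Cl2/MeOH, −78 °C; Me2S) rejoins the route at 17.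

**Step 7.** The most likely failures are proton transfer from 12 to the enolate (enolisation in place of addition), β-elimination of methoxide from the enolate of 13, retro-aldol cleavage on warming, and erosion of facial selectivity. Fallback: use a less basic two-carbon nucleophile and add the formyl carbon afterwards. Set out from 12 and carry out a Reformatsky reaction with methyl bromoacetate and Zn in THF to give methyl 2-[(1R,2R,5S,6S)-5-{[tert-butyl(dimethyl)silyl]oxy}-2-hydroxy-7-oxabicyclo[4.1.0]heptan-2-yl]acetate F7. Silylate with TESOTf and 2,6-lutidine to its triethylsilyl ether F8. Deprotonate with LiN(iPr)2 at −78 °C and formylate with 2,2,2-trifluoroethyl formate to rejoin the route at 17.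

**Step 2.** The most likely failures are erosion of geometry at the new C8=C9 bond and conjugate addition of the phosphonate anion to the enoate. Fallback: build the diene in two stereodefined operations. Set out from 3 and apply a Takai olefination (CHI3, CrCl2, THF, 0 °C) to give methyl (2E,6R,8E)-9-iodo-6-methylnona-2,8-dienoate F9. Couple F9 with (E)-prop-1-enylboronic acid pinacol ester under Suzuki–Miyaura conditions (Pd(PPh3)4, aq. K3PO4, THF, 50 °C) to rejoin the route at 5.

## Further compounds

```
F1 | step 10 | S-tert-butyl 3-[(1R,2R,4aS,6R,8aR)-2,6-dimethyl-1,2,4a,5,6,7,8,8a-octahydronaphthalen-1-yl]-3-oxopropanethioate | C[C@@H]1CC[C@H]2[C@H](C(=O)CC(=O)SC(C)(C)C)[C@H](C)C=C[C@@H]2C1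
F2 | step 11 | methyl (3E)-3-({[tert-butyl(dimethyl)silyl]oxy}imino)-2-[(1R,2R,5S,6S)-5-{[tert-butyl(dimethyl)silyl]oxy}-2-[(triethylsilyl)oxy]-7-oxabicyclo[4.1.0]heptan-2-yl]propanoate | COC(=O)C(/C=N/O[Si](C)(C)C(C)(C)C)[C@]1(O[Si](CC)(CC)CC)CC[C@H](O[Si](C)(C)C(C)(C)C)[C@H]2O[C@H]21
F3 | step 11 | methyl (2Z)-3-[{[tert-butyl(dimethyl)silyl]oxy}{3-[(1R,2R,4aS,6R,8aR)-2,6-dimethyl-1,2,4a,5,6,7,8,8a-octahydronaphthalen-1-yl]-3-oxopropanoyl}amino]-2-[(1R,2R,5S,6S)-5-{[tert-butyl(dimethyl)silyl]oxy}-2-[(triethylsilyl)oxy]-7-oxabicyclo[4.1.0]heptan-2-yl]prop-2-enoate | C[C@@H]1CC[C@H]2[C@H](C(=O)CC(=O)N(O[Si](C)(C)C(C)(C)C)/C=C(\C(=O)OC)[C@]3(O[Si](CC)(CC)CC)CC[C@H](O[Si](C)(C)C(C)(C)C)[C@H]4O[C@H]43)[C@H](C)C=C[C@@H]2C1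
F4 | step 11 | 1-{[tert-butyl(dimethyl)silyl]oxy}-3-{[(1R,2R,4aS,6R,8aR)-2,6-dimethyl-1,2,4a,5,6,7,8,8a-octahydronaphthalen-1-yl]carbonyl}-5-[(1R,2R,5S,6S)-5-{[tert-butyl(dimethyl)silyl]oxy}-2-[(triethylsilyl)oxy]-7-oxabicyclo[4.1.0]heptan-2-yl]-4-hydroxypyridin-2(1H)-one | C[C@@H]1CC[C@H]2[C@H](C(=O)c3c(O)c([C@]4(O[Si](CC)(CC)CC)CC[C@H](O[Si](C)(C)C(C)(C)C)[C@H]5O[C@H]54)cn(O[Si](C)(C)C(C)(C)C)c3=O)[C@H](C)C=C[C@@H]2C1
F5 | step 8 | methyl 2-[(1R,2R,5S,6S)-5-{[tert-butyl(dimethyl)silyl]oxy}-2-hydroxy-7-oxabicyclo[4.1.0]heptan-2-yl]but-3-enoate (both epimers at C2 of the butenoate) | COC(=O)C(C=C)[C@]1(O)CC[C@H](O[Si](C)(C)C(C)(C)C)[C@H]2O[C@H]21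
F6 | step 8 | methyl 2-[(1R,2R,5S,6S)-5-{[tert-butyl(dimethyl)silyl]oxy}-2-[(triethylsilyl)oxy]-7-oxabicyclo[4.1.0]heptan-2-yl]but-3-enoate (both epimers at C2 of the butenoate) | COC(=O)C(C=C)[C@]1(O[Si](CC)(CC)CC)CC[C@H](O[Si](C)(C)C(C)(C)C)[C@H]2O[C@H]21
F7 | step 7 | methyl 2-[(1R,2R,5S,6S)-5-{[tert-butyl(dimethyl)silyl]oxy}-2-hydroxy-7-oxabicyclo[4.1.0]heptan-2-yl]acetate | COC(=O)C[C@]1(O)CC[C@H](O[Si](C)(C)C(C)(C)C)[C@H]2O[C@H]21
F8 | step 7 | methyl 2-[(1R,2R,5S,6S)-5-{[tert-butyl(dimethyl)silyl]oxy}-2-[(triethylsilyl)oxy]-7-oxabicyclo[4.1.0]heptan-2-yl]acetate | COC(=O)C[C@]1(O[Si](CC)(CC)CC)CC[C@H](O[Si](C)(C)C(C)(C)C)[C@H]2O[C@H]21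
F9 | step 2 | methyl (2E,6R,8E)-9-iodo-6-methylnona-2,8-dienoate | C[C@H](CC/C=C/C(=O)OC)C/C=C/I
A1 | alternative 1 | cis-fused 4,4-dimethoxy-2,6-dimethyl-4a,5,8,8a-tetrahydronaphthalen-1(4H)-one | CC1=CC[C@@H]2C(=O)C(C)=CC(OC)(OC)[C@@H]2C1
A2 | alternative 1 | 4,4-dimethoxy-2-methylcyclohexa-2,5-dien-1-one | CC1=CC(OC)(OC)C=CC1=O
A3 | alternative 1 | isoprene, 2-methylbuta-1,3-diene | C=CC(C)=C
A4 | alternative 1 | dichlorobis(propan-2-olato)titanium, TiCl2(OiPr)2 | CC(C)O[Ti](Cl)(Cl)OC(C)C
A5 | alternative 1 | 1,1′-bi-2-naphthol (single atropisomer, chosen to give A1; axial chirality not encoded) | Oc1ccc2ccccc2c1-c1c(O)ccc2ccccc12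
A6 | alternative 2 | 5-(7-oxabicyclo[4.1.0]hept-2-en-6-yl)-1,4-bis{[2-(trimethylsilyl)ethoxy]methoxy}pyridin-2(1H)-one (vinyl epoxide; the pyridone sits on the fully substituted epoxide carbon) | O=c1cc(OCOCC[Si](C)(C)C)c([C@]23CCC=C[C@H]2O3)cn1OCOCC[Si](C)(C)C
A7 | alternative 2 | 5-(cyclohexa-1,3-dien-1-yl)-1,4-bis{[2-(trimethylsilyl)ethoxy]methoxy}pyridin-2(1H)-one | O=c1cc(OCOCC[Si](C)(C)C)c(C2=CC=CCC2)cn1OCOCC[Si](C)(C)C
A8 | alternative 3 | dimethyl 2-[(1R,2R,5R)-5-methyl-2-(prop-1-en-2-yl)cyclohexyl]propanedioate (all-equatorial isomer) | C[C@@H]1CC[C@@H](C(C)=C)[C@H](C(C(=O)OC)C(=O)OC)C1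
A9 | alternative 3 | dimethyl 2-[(3R)-3,7-dimethyloct-6-en-1-ylidene]propanedioate | C[C@H](CCC=C(C)C)CC=C(C(=O)OC)C(=O)OC
A10 | alternative 3 | zinc dibromide, ZnBr2 | [Zn+2].[Br-].[Br-]
A11 | alternative 3 | dimethyl malonate, dimethyl propanedioate | COC(=O)CC(=O)OC
```
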